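## Retrosynthetic overview

1. **Feature.** In the nine-membered ring the atoms N, N–CH (bearing the methylbutyrolactone), CH2 and the ketone C=O lie between the lactam carbonyl carbon and the ketone α-CH. Removing these four atoms joins those two carbons. What remains is a cyclopentanone carrying the four atoms as a 2-(β-aminoacyl) side chain.
2. **Last bond.** The azepanone N–CH2 bond is cut back to the N–H nine-membered lactam with a C4 aldehyde arm. Closure is by acidic reductive N-alkylation, because amide-anion alkylation would enolise the β-acyloxy/β-amido ketone.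
3. **Fused γ-lactone.** The C–O bond is cut back to a silyloxy ester. This lactone is closed only after the expansion, because the fragmentation erases the quaternary carbon. A soft-enolate Michael addition anti to the silyloxy group is therefore acceptable.
4. **Key bond.** Cutting the lactam N–C(=O) bond and re-forming the C–C bond leads to a 2-alkyl-2-(β-aminoacyl)cyclopentanone. It is built from silyloxycyclopentenone (iodination, B-alkyl Suzuki coupling, ethyl cuprate with kinetic protonation), an aspartate-derived β-amino acid (C-acylation) and 1-nitropropene.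
5. **Ring order.** Cyclopentanone (chiral pool) and side-chain γ-lactone, then the transient six-membered cyclol, then the nine-membered lactam, then the fused γ-lactone, then the azepanone.

Key step: step 13

**Assumption.** The ketone α-carbon is taken to be most stable with the ketone carbon and the CH–Et ring carbon trans on the fused lactone, as in the natural product, so equilibration should give the required epimer. Locants: cyclopentanone C-1 = ring C=O, C-2 = acyl-bearing carbon; azonane N-1, C-2 = lactam C=O, C-7 = ketone.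

## Route

Step 1
Reactants: 1 (4R)-4-(tert-butyldimethylsilyloxy)cyclopent-2-en-1-one
Product: 2 (4R)-4-(tert-butyldimethylsilyloxy)-2-iodocyclopent-2-en-1-one
Conditions: I2, pyridine–CH2Cl2 (1:1), 0 °C → rt
Reagents that add atoms: iodine, II
Why: Pyridine-mediated α-iodination of an enone (conjugate addition of pyridine, iodination of the enolate, E1cB loss of pyridine) is established for 4-silyloxycyclopentenones and leaves C-4 untouched.

Step 2
Reactants: 2 (4R)-4-(tert-butyldimethylsilyloxy)-2-iodocyclopent-2-en-1-one; 3 4-(benzyloxy)but-1-ene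
Product: 5 (4R)-2-[4-(benzyloxy)butyl]-4-(tert-butyldimethylsilyloxy)cyclopent-2-en-1-one, via B-alkyl borane 4 (not isolated)
Conditions: 3, 9-BBN-H, THF, 0 °C → rt; then 2, PdCl2(dppf) (5 mol %), Ph3As, Cs2CO3, DMF–THF–H2O, rt
Reagents that add atoms: none
Why: Anti-Markovnikov hydroboration followed by B-alkyl Suzuki–Miyaura coupling with the α-iodoenone at room temperature installs the C4 arm, which a direct α-alkylation of the enone cannot do, without base-induced loss of the silyloxy group.

Step 3
Reactants: 5 (4R)-2-[4-(benzyloxy)butyl]-4-(tert-butyldimethylsilyloxy)cyclopent-2-en-1-one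
Product: 7 (2S,3R,4R)-2-[4-(benzyloxy)butyl]-4-(tert-butyldimethylsilyloxy)-3-ethylcyclopentan-1-one (arm and ethyl cis; ethyl and OTBS trans), via magnesium enolate 6 (not isolated)
Conditions: EtMgBr (2.4 equiv), CuBr·SMe2 (1.2 equiv), THF–Me2S, −78 °C; then ethyl salicylate (excess), −78 °C; aq NH4Cl; neutral supports only
Reagents that add atoms: ethylmagnesium bromide, CC[Mg]Br
Why: Dialkylcuprate 1,4-addition occurs anti to the C-4 silyloxy group (sets C-3), and low-temperature protonation of the enolate by a chelating phenol should come from the face opposite the new ethyl group, giving the contra-thermodynamic 2,3-cis ketone (diastereoselective kinetic protonation).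

Step 4
Reactants: 8 N-benzyloxycarbonyl-L-aspartic acid 4-tert-butyl ester
Product: 10 tert-butyl (3S)-3-(benzyloxycarbonylamino)-4-[methoxy(methyl)amino]-4-oxobutanoate, via acyl imidazolide 9 (not isolated)
Conditions: CDI, CH2Cl2, 0 °C → rt; then MeNH(OMe)·HCl, rt
Reagents that add atoms: N,O-dimethylhydroxylamine hydrochloride, CNOC.Cl
Why: Imidazolide activation and N-methoxy-N-methylamide formation at the free α-carboxyl group proceed without racemising the urethane-protected centre.

Step 5
Reactants: 10 tert-butyl (3S)-3-(benzyloxycarbonylamino)-4-[methoxy(methyl)amino]-4-oxobutanoate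
Product: 11 tert-butyl (3S)-3-(benzyloxycarbonylamino)-4-oxobutanoate
Conditions: LiAlH4, THF, −40 → −10 °C; aq KHSO4; used crude
Reagents that add atoms: none
Why: Hydride addition to the N-methoxy-N-methylamide stops at the chelated tetrahedral intermediate, so the aldehyde appears only on work-up, the tert-butyl ester survives, and immediate use avoids epimerisation.

Step 6
Reactants: 11 tert-butyl (3S)-3-(benzyloxycarbonylamino)-4-oxobutanoate; 12 methyl (2R)-3-bromo-2-methylpropanoate
Product: 16 tert-butyl (3S)-3-(benzyloxycarbonylamino)-3-[(2S,4S)-4-methyl-5-oxooxolan-2-yl]propanoate, via zinc homoenolate 13 (not isolated), via titanium homoenolate 14 (not isolated), via hydroxy ester 15 (not isolated)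
Conditions: 12, Zn, LiCl, THF, 40 °C; Cl2Ti(OiPr)2, CH2Cl2–THF, −30 °C; 11, −30 → −10 °C; then AcOH, toluene, 60 °C
Reagents that add atoms: none
Why: Chelation-controlled addition of a Lewis-acidic titanium homoenolate to the N–H carbamate aldehyde should give the syn (S) carbinol, the CH(CH3) centre comes unchanged from the chiral pool, and mild acid lactonises onto the methyl ester rather than the tert-butyl ester to give the cis-2,4-disubstituted γ-lactone.

Step 7
Reactants: 16 tert-butyl (3S)-3-(benzyloxycarbonylamino)-3-[(2S,4S)-4-methyl-5-oxooxolan-2-yl]propanoate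
Product: 17 (3S)-3-(benzyloxycarbonylamino)-3-[(2S,4S)-4-methyl-5-oxooxolan-2-yl]propanoic acid
Conditions: TFA–CH2Cl2 (1:2), 0 °C → rt
Reagents that add atoms: none
Why: Acidolysis of the tert-butyl ester (loss of isobutene) leaves the Cbz group and the γ-lactone intact.

Step 8
Reactants: 7 (2S,3R,4R)-2-[4-(benzyloxy)butyl]-4-(tert-butyldimethylsilyloxy)-3-ethylcyclopentan-1-one; 17 (3S)-3-(benzyloxycarbonylamino)-3-[(2S,4S)-4-methyl-5-oxooxolan-2-yl]propanoic acid
Product: 20 (3S,4R,5S)-5-[4-(benzyloxy)butyl]-3-(tert-butyldimethylsilyloxy)-4-ethyl-2-acylcyclopentan-1-one with acyl = the propanoyl residue of 17 (C-2 labile and largely enolised), via lithium enolate 18 (not isolated), via acyl imidazolide 19 (not isolated)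
Conditions: 17, CDI, THF, rt; separately 7, LiHMDS (3 equiv in all), THF, −78 °C; combine, −78 → −40 °C; aq NH4Cl
Reagents that add atoms: none
Why: In this Claisen-type C-acylation kinetic deprotonation takes the unhindered CH2 rather than the tertiary C–H (so the cis centre is kept), the β-silyloxy enolate does not eliminate at −78 °C, the imidazolide favours C- over O-acylation, and the extra base covers the carbamate N–H and the acidic product.

Step 9
Reactants: 21 1-nitropropan-2-ol
Product: 23 (E)-1-nitroprop-1-ene, via mesylate 22 (not isolated)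
Conditions: MsCl, Et3N (2.2 equiv), CH2Cl2, 0 °C
Reagents that add atoms: none
Why: Mesylation of the β-nitro alcohol and E1cB elimination give the (E)-nitroalkene.

Step 10
Reactants: 20 β-diketone; 23 (E)-1-nitroprop-1-ene
Product: 24 (2R,3S,4R,5S)-2-acyl-5-[4-(benzyloxy)butyl]-3-(tert-butyldimethylsilyloxy)-4-ethyl-2-[(2S)-1-nitropropan-2-yl]cyclopentan-1-one (nitropropyl group trans to OTBS)
Conditions: 23 (3 equiv), 1-[3,5-bis(trifluoromethyl)phenyl]-3-[2-(dimethylamino)cyclohexyl]thiourea (10 mol %, antipode chosen for Re-face attack at C-2 of 23), toluene, 0 °C → rt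
Reagents that add atoms: none
Why: The organocatalytic Michael addition of a 2-acylcyclopentanone to a nitroalkene builds a quaternary carbon next to a tertiary one under nearly neutral conditions (no O-alkylation, no loss of OTBS, no epimerisation), the ring directing attack anti to OTBS and the catalyst fixing the (S) CH(CH3) centre, while the quaternary configuration is immaterial because step 13 erases it.

Step 11
Reactants: 24 nitro diketone
Product: 26 methyl ester (as 24 with CH2NO2 replaced by CO2CH3; CH(CH3) centre S), via carboxylic acid 25 (not isolated)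
Conditions: NaNO2, AcOH, DMSO, 35 °C; crude acid, TMSCHN2, toluene–MeOH, 0 °C
Reagents that add atoms: water, O; (trimethylsilyl)diazomethane, C[Si](C)(C)C=[N+]=[N-]
Why: Nitrite/acetic acid oxidation of the primary nitroalkane (Nef-type, via the nitrolic acid) reaches the acid without a strongly basic nitronate stage that would cleave the non-enolisable diketone or scramble the adjacent centre, and diazo esterification prevents pseudo-acid formation with the γ-ketones.

Step 12
Reactants: 26 Cbz- and benzyl-protected methyl ester
Product: 27 ammonium trifluoroacetate of the amino alcohol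
Conditions: H2 (1 atm), Pd(OH)2/C, TFA (1.1 equiv), EtOAc, rt; filter, concentrate
Reagents that add atoms: trifluoroacetic acid, OC(=O)C(F)(F)F
Why: Hydrogenolysis removes the Cbz group and the benzyl ether in one operation, and the added acid holds the amine as its salt so that neither reductive amination on the catalyst nor acyl transfer can start before hydrogen and palladium are removed.

Step 13
Reactants: 27 ammonium trifluoroacetate
Product: 30 nine-membered keto-lactam (azonane-2,7-dione: 3-(4-hydroxybutyl), 4-ethyl, 5-OTBS, 6-[(2S)-1-methoxy-1-oxopropan-2-yl], 9-[(2S,4S)-4-methyl-5-oxooxolan-2-yl]; centres as in 36), via free amine 28 (not isolated), via cyclol 29 (not isolated)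
Conditions: Et3N (1.2 equiv), AcOH (2 equiv), water-saturated CHCl3, rt → 45 °C
Reagents that add atoms: none
Why: Neutralisation frees amine 28, whose nitrogen adds to the ring ketone C-1 (6-exo-trig) to give cyclol 29; push from the N and O lone pairs, helped by acetic acid protonating the side-chain ketone, then breaks the C-1–C-2 bond shared by the five- and six-membered rings (retro-Claisen), which creates the lactam C=O and releases C-2 as the enol of the side-chain ketone. The closest known reaction type is the side-chain-insertion (successive) ring expansion of C-acylated cyclic β-keto esters by a tethered amine, together with the amine-induced cleavage of non-enolisable 1,3-diketones. The nine-membered ring is therefore not closed end to end: only a six-membered ring is closed, and scission of the fusion bond merges the two rings (5 + 6 − 2 = 9 atoms). The one new stereocentre, the ketone α-CH (C-6 of 30), comes from ketonisation of that enol, so the configuration of the quaternary carbon of 28 is erased (both of its epimers converge) and C-6 is finally fixed under thermodynamic control by the fused lactone in step 14. The amine must choose C-1 over the side-chain ketone (four-membered ring, impossible), the methyl ester (seven-membered) and the adjacent γ-lactone (strained 7-oxa-2-azabicyclo[2.2.1]heptane intermediate and, unlike ketone addition, no help from the acidic buffer), and the cyclol must expel C-2 rather than C-5, which only C-2 allows because it alone carries a second carbonyl group. The weakly acidic, wet medium keeps imine formation reversible and spares the epimerisable C-5–H, the β-silyloxy group and the β-amino ketone from base.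

Step 14
Reactants: 30 nine-membered keto-lactam
Product: 32 N–H nine-membered keto-lactam with both γ-lactones and a 4-hydroxybutyl arm (fused lactone trans across C-5/C-6), via hydroxy ester 31 (not isolated)
Conditions: HF·pyridine, THF, 0 °C → rt; then DBU (0.1 equiv), CH2Cl2, rt
Reagents that add atoms: none
Why: Desilylation frees the C-5 hydroxyl, which closes the γ-lactone on the methyl ester (5-exo-trig transesterification), and catalytic base equilibrates the ketone α-carbon through its enolate to the trans-fused epimer, β-elimination of the lactone oxygen being a stereoelectronically slow retro-5-endo-trig process.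

Step 15
Reactants: 32 hydroxybutyl bis-lactone lactam
Product: 33 the corresponding 4-oxobutyl aldehyde
Conditions: DMP, NaHCO3, CH2Cl2, 0 °C → rt
Reagents that add atoms: none
Why: Periodinane oxidation of the only free alcohol under buffered neutral conditions leaves the epimerisable ketone α-centre, the lactones and the lactam N–H untouched.

Step 16
Reactants: 33 aldehyde
Product: 36 target, via hemiaminal 34 (not isolated), via N-acyliminium ion 35 (not isolated)
Conditions: TFA, Et3SiH (3 equiv), CH2Cl2, 0 °C → rt
Reagents that add atoms: none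
Why: In this intramolecular reductive N-alkylation of a secondary lactam (N-acyliminium formation, then ionic hydrogenation) the transoid lactam rotamer places N–H next to the C-3 arm, the seven-membered hemiaminal ionises in TFA, and the cation should take hydride from the silane much faster than the hindered ketone, all under acid so that no ketone enolate can expel the β-amido or β-acyloxy groups.

## Compound list

1 | (4R)-4-(tert-butyldimethylsilyloxy)cyclopent-2-en-1-one | O=C1C=C[C@H](O[Si](C)(C)C(C)(C)C)C1 | starting material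
2 | (4R)-4-(tert-butyldimethylsilyloxy)-2-iodocyclopent-2-en-1-one | O=C1C(I)=C[C@H](O[Si](C)(C)C(C)(C)C)C1 | intermediate
3 | 4-(benzyloxy)but-1-ene | C=CCCOCc1ccccc1 | starting material
4 | 9-[4-(benzyloxy)butyl]-9-borabicyclo[3.3.1]nonane | c1ccccc1COCCCCB2C3CCCC2CCC3 | intermediate
5 | (4R)-2-[4-(benzyloxy)butyl]-4-(tert-butyldimethylsilyloxy)cyclopent-2-en-1-one | O=C1C(CCCCOCc2ccccc2)=C[C@H](O[Si](C)(C)C(C)(C)C)C1 | intermediate
6 | bromomagnesium C-1/C-2 enolate from ethyl addition to 5 | CC[C@H]1[C@H](O[Si](C)(C)C(C)(C)C)CC(O[Mg]Br)=C1CCCCOCc2ccccc2 | intermediate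
7 | (2S,3R,4R)-2-[4-(benzyloxy)butyl]-4-(tert-butyldimethylsilyloxy)-3-ethylcyclopentan-1-one | CC[C@H]1[C@H](O[Si](C)(C)C(C)(C)C)CC(=O)[C@H]1CCCCOCc2ccccc2 | intermediate
8 | N-benzyloxycarbonyl-L-aspartic acid 4-tert-butyl ester | CC(C)(C)OC(=O)C[C@@H](C(=O)O)NC(=O)OCc1ccccc1 | starting material
9 | 1-acyl imidazolide of 8 | CC(C)(C)OC(=O)C[C@@H](C(=O)n1ccnc1)NC(=O)OCc2ccccc2 | intermediate
10 | tert-butyl (3S)-3-(Cbz-amino)-4-[methoxy(methyl)amino]-4-oxobutanoate | CC(C)(C)OC(=O)C[C@@H](C(=O)N(C)OC)NC(=O)OCc1ccccc1 | intermediate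
11 | tert-butyl (3S)-3-(Cbz-amino)-4-oxobutanoate | CC(C)(C)OC(=O)C[C@@H](C=O)NC(=O)OCc1ccccc1 | intermediate
12 | methyl (2R)-3-bromo-2-methylpropanoate | COC(=O)[C@@H](C)CBr | starting material
13 | [(2R)-3-methoxy-2-methyl-3-oxopropyl]zinc bromide | COC(=O)[C@@H](C)C[Zn]Br | intermediate
14 | chloro(diisopropoxy)[(2R)-3-methoxy-2-methyl-3-oxopropyl]titanium | COC(=O)[C@@H](C)C[Ti](Cl)(OC(C)C)OC(C)C | intermediate
15 | 1-tert-butyl 7-methyl (3S,4S,6S)-3-(Cbz-amino)-4-hydroxy-6-methylheptanedioate | CC(C)(C)OC(=O)C[C@@H]([C@@H](O)C[C@H](C)C(=O)OC)NC(=O)OCc1ccccc1 | intermediate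
16 | tert-butyl (3S)-3-(Cbz-amino)-3-[(2S,4S)-4-methyl-5-oxooxolan-2-yl]propanoate | CC(C)(C)OC(=O)C[C@@H]([C@@H]1C[C@H](C)C(=O)O1)NC(=O)OCc2ccccc2 | intermediate
17 | (3S)-3-(Cbz-amino)-3-[(2S,4S)-4-methyl-5-oxooxolan-2-yl]propanoic acid | OC(=O)C[C@@H]([C@@H]1C[C@H](C)C(=O)O1)NC(=O)OCc2ccccc2 | intermediate
18 | kinetic lithium enolate of 7 | CC[C@H]1[C@H](O[Si](C)(C)C(C)(C)C)C=C(O[Li])[C@H]1CCCCOCc2ccccc2 | intermediate
19 | acyl imidazolide of 17 | O=C(C[C@@H]([C@@H]1C[C@H](C)C(=O)O1)NC(=O)OCc2ccccc2)n3ccnc3 | intermediate
20 | 2-acylcyclopentanone (β-diketone, C-2 labile) | CC[C@H]1[C@H](O[Si](C)(C)C(C)(C)C)C(C(=O)C[C@@H]([C@@H]2C[C@H](C)C(=O)O2)NC(=O)OCc3ccccc3)C(=O)[C@H]1CCCCOCc4ccccc4 | intermediate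
21 | 1-nitropropan-2-ol | CC(O)C[N+](=O)[O-] | starting material
22 | 1-nitropropan-2-yl methanesulfonate | CC(C[N+](=O)[O-])OS(C)(=O)=O | intermediate
23 | (E)-1-nitroprop-1-ene | C/C=C/[N+](=O)[O-] | intermediate
24 | quaternary nitro diketone (2R; side-chain CH(CH3) S) | CC[C@H]1[C@H](O[Si](C)(C)C(C)(C)C)[C@]([C@H](C)C[N+](=O)[O-])(C(=O)C[C@@H]([C@@H]2C[C@H](C)C(=O)O2)NC(=O)OCc3ccccc3)C(=O)[C@H]1CCCCOCc4ccccc4 | intermediate
25 | corresponding carboxylic acid | CC[C@H]1[C@H](O[Si](C)(C)C(C)(C)C)[C@]([C@H](C)C(=O)O)(C(=O)C[C@@H]([C@@H]2C[C@H](C)C(=O)O2)NC(=O)OCc3ccccc3)C(=O)[C@H]1CCCCOCc4ccccc4 | intermediate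
26 | corresponding methyl ester | CC[C@H]1[C@H](O[Si](C)(C)C(C)(C)C)[C@]([C@H](C)C(=O)OC)(C(=O)C[C@@H]([C@@H]2C[C@H](C)C(=O)O2)NC(=O)OCc3ccccc3)C(=O)[C@H]1CCCCOCc4ccccc4 | intermediate
27 | ammonium trifluoroacetate of the amino alcohol | CC[C@H]1[C@H](O[Si](C)(C)C(C)(C)C)[C@]([C@H](C)C(=O)OC)(C(=O)C[C@@H]([C@@H]2C[C@H](C)C(=O)O2)[NH3+])C(=O)[C@H]1CCCCO.[O-]C(=O)C(F)(F)F | intermediate
28 | 2-(β-aminoacyl)cyclopentanone, free amine (key-step precursor) | CC[C@H]1[C@H](O[Si](C)(C)C(C)(C)C)[C@]([C@H](C)C(=O)OC)(C(=O)C[C@@H]([C@@H]2C[C@H](C)C(=O)O2)N)C(=O)[C@H]1CCCCO | intermediate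
29 | six-membered cyclol (cis-fused to the cyclopentane) | CC[C@H]1[C@H](O[Si](C)(C)C(C)(C)C)[C@]2([C@H](C)C(=O)OC)C(=O)C[C@@H]([C@@H]3C[C@H](C)C(=O)O3)N[C@]2(O)[C@H]1CCCCO | intermediate
30 | nine-membered N–H keto-lactam, silyloxy ester form (key-step product) | CC[C@H]1[C@H](O[Si](C)(C)C(C)(C)C)[C@@H]([C@H](C)C(=O)OC)C(=O)C[C@@H]([C@@H]2C[C@H](C)C(=O)O2)NC(=O)[C@H]1CCCCO | intermediate
31 | desilylated hydroxy ester | CC[C@H]1[C@H](O)[C@@H]([C@H](C)C(=O)OC)C(=O)C[C@@H]([C@@H]2C[C@H](C)C(=O)O2)NC(=O)[C@H]1CCCCO | intermediate
32 | nine-membered N–H keto-lactam with both lactones and 4-hydroxybutyl arm | CC[C@H]1[C@@H]2OC(=O)[C@@H](C)[C@H]2C(=O)C[C@@H]([C@@H]3C[C@H](C)C(=O)O3)NC(=O)[C@H]1CCCCO | intermediate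
33 | corresponding 4-oxobutyl aldehyde | CC[C@H]1[C@@H]2OC(=O)[C@@H](C)[C@H]2C(=O)C[C@@H]([C@@H]3C[C@H](C)C(=O)O3)NC(=O)[C@H]1CCCC=O | intermediate
34 | seven-membered N-acyl hemiaminal | CC[C@H]1[C@@H]2OC(=O)[C@@H](C)[C@H]2C(=O)C[C@@H]([C@@H]3C[C@H](C)C(=O)O3)N4C(O)CCC[C@@H]1C4=O | intermediate
35 | N-acyliminium trifluoroacetate | CC[C@H]1[C@@H]2OC(=O)[C@@H](C)[C@H]2C(=O)C[C@@H]([C@@H]3C[C@H](C)C(=O)O3)[N+]4=CCCC[C@@H]1C4=O.[O-]C(=O)C(F)(F)F | intermediate
36 | target | CC[C@H]1[C@@H]2OC(=O)[C@@H](C)[C@H]2C(=O)C[C@@H]([C@@H]2C[C@H](C)C(=O)O2)N2CCCC[C@@H]1C2=O | target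

## Step count

Total step count: 16.
Longest linear sequence: 12 steps (8 → 36 through steps 4–8 and 10–16).

## Steps most likely to fail

**Step 13.** The cyclol may form reversibly while the C–C cleavage stays too slow, because only a mono-ketone enol is expelled. Dehydration to the cyclic imine, loss of ammonia from the β-amino ketone, or O→N acyl shift from the neighbouring γ-lactone could then take over.

The fallback raises the ground-state strain and improves the leaving enolate by closing the fused lactone before the expansion, through an oxygen tether. It sets out from 20.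
- HF·pyridine would give the hydroxy diketone F1.
- Esterification with (S)-2-bromopropanoic acid (DIC, catalytic DMAP, 0 °C) would give the bromopropanoate F2.
- Cs2CO3 in MeCN at 0 °C would let the diketone enolate displace bromide within the tether (5-exo-tet, inversion). The new C–C bond is forced cis to the oxygen, giving the cis-lactone-fused Cbz diketone F3.
- Hydrogenolysis as in step 12 would give the ammonium salt F4.
- The buffer of step 13 would free the lactone-fused amino diketone F5, which should pass through the tricyclic cyclol F6.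

The fallback comes back to the route at 32.

**Step 16.** The seven-membered N-acyliminium ion may form slowly. The silane could then reduce the aldehyde or the ketone first, or the ketone enol could trap the cation in a transannular Mannich closure.

The fallback separates ring closure from reduction. It sets out from 33. Catalytic camphorsulfonic acid with 4 Å molecular sieves in warm toluene would dehydrate the hemiaminal to the cyclic enamide F7. Neutral hydrogenation (H2, Pd/C, EtOAc) would then bring it back to the route at 36.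

**Step 10.** Conversion may be poor at the hindered carbon next to the silyloxy group, and facial control at the nitroalkene may be insufficient when catalyst and substrate are mismatched.

The fallback replaces the catalyst-controlled addition by a stereospecific substitution from the chiral pool. It sets out from 20. The sodium enolate (NaH, 1 equiv, THF, 0 °C) would be alkylated with methyl (S)-2-(trifluoromethylsulfonyloxy)propanoate at −78 → 0 °C. This SN2 reaction with inversion fixes the (S) CH(CH3) centre. The fallback comes back to the route directly at 26, bypassing 24 and 25. It makes no compound outside the list (F0).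

## Further compounds

F1 | step 13 | hydroxy diketone (20 without TBS) | CC[C@H]1[C@H](O)C(C(=O)C[C@@H]([C@@H]2C[C@H](C)C(=O)O2)NC(=O)OCc3ccccc3)C(=O)[C@H]1CCCCOCc4ccccc4
F2 | step 13 | (S)-2-bromopropanoate of F1 | CC[C@H]1[C@H](OC(=O)[C@H](C)Br)C(C(=O)C[C@@H]([C@@H]2C[C@H](C)C(=O)O2)NC(=O)OCc3ccccc3)C(=O)[C@H]1CCCCOCc4ccccc4
F3 | step 13 | cis-lactone-fused Cbz diketone | CC[C@H]1[C@@H]2OC(=O)[C@@H](C)[C@]2(C(=O)C[C@@H]([C@@H]3C[C@H](C)C(=O)O3)NC(=O)OCc4ccccc4)C(=O)[C@H]1CCCCOCc5ccccc5
F4 | step 13 | ammonium trifluoroacetate of the lactone-fused amino diketone | CC[C@H]1[C@@H]2OC(=O)[C@@H](C)[C@]2(C(=O)C[C@@H]([C@@H]3C[C@H](C)C(=O)O3)[NH3+])C(=O)[C@H]1CCCCO.[O-]C(=O)C(F)(F)F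
F5 | step 13 | cis-lactone-fused 2-(β-aminoacyl)cyclopentanone, free amine | CC[C@H]1[C@@H]2OC(=O)[C@@H](C)[C@]2(C(=O)C[C@@H]([C@@H]3C[C@H](C)C(=O)O3)N)C(=O)[C@H]1CCCCO
F6 | step 13 | tricyclic cyclol | CC[C@H]1[C@@H]2OC(=O)[C@@H](C)[C@@]23C(=O)C[C@@H]([C@@H]4C[C@H](C)C(=O)O4)N[C@@]3(O)[C@H]1CCCCO
F7 | step 16 | cyclic enamide | CC[C@H]1[C@@H]2OC(=O)[C@@H](C)[C@H]2C(=O)C[C@@H]([C@@H]3C[C@H](C)C(=O)O3)N4C=CCC[C@@H]1C4=O
F0 | step 10 | none | none
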